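**Retrosynthetic overview**

1. Rings A and B (the trans-decalin) and the stereocentres C5, C8, C9 and C10, including the C8–O bond, are taken intact from (−)-sclareol 1. No ring is formed and no C–C bond is made anywhere in the route.
2. C15–O disconnection: the C15 oxygen comes from an oxidative 1,3-transposition of the C13 tertiary allylic alcohol of 1, giving the (13E)-enal 2.
3. Acyl C15–O and C13–H disconnection: labdanolic acid 3 comes from 2 plus water by a carbene-catalysed asymmetric redox hydration (new), which sets C13.
4. Formate C–O disconnection: the target 6 comes from 3 and formic acid 4, through the transient mixed anhydride 5.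
5. Order of events: rings present from the start; then the C15–O bond; then the acid C–O bond together with C13; last the O8–CHO bond.

Assumption: labdane numbering is used (side-chain stereocentre = C13, formate-bearing carbon = C8). The sense of induction of the catalyst-controlled steps is assigned by analogy; if it proves opposite, the equally available antipodal catalyst is used.

**Step 1**
Reactants: 1 (−)-sclareol [(13R)-labd-14-ene-8α,13-diol]
Product: 2 (13E)-8α-hydroxylabd-13-en-15-al
Conditions: [C5H5NH][CrO3Cl] (pyridinium chlorochromate, 3 equiv), SiO2, 4 Å MS, CH2Cl2, 23 °C; flash chromatography to separate the 13E isomer from the minor 13Z isomer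
Reagents that add atoms: pyridinium chlorochromate, [O-][Cr](=O)(=O)Cl.c1cc[nH+]cc1
Why: Babler–Dauben oxidative transposition: the C13 chromate ester undergoes a [3,3]-sigmatropic shift that forms the C15–O bond and the C13=C14 alkene and is then oxidised to the enal, while the tertiary non-allylic 8α-OH has no carbinol hydrogen and survives; the alkene is expected as roughly 2:1 13E/13Z, and the C13 stereocentre of 1 is erased on purpose.

**Step 2**
Reactants: 2 (13E)-8α-hydroxylabd-13-en-15-al
Product: 3 labdanolic acid [(13S)-8α-hydroxylabdan-15-oic acid]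
Conditions: (5aS,10bR)-2-mesityl-5a,10b-dihydro-4H,6H-indeno[2,1-b][1,2,4]triazolo[4,3-d][1,4]oxazin-2-ium chloride (10 mol %), 1-[3,5-bis(trifluoromethyl)phenyl]-3-[trans-2-(dimethylamino)cyclohexyl]thiourea (20 mol %, the enantiomer matched to the carbene), DMAP (20 mol %), H2O (5 equiv), toluene/THF 4:1, 23 °C
Reagents that add atoms: water, O
Why: Proposed new method: the chiral triazolylidene adds to C15 and forms the extended Breslow intermediate in which the 13E geometry is kept, so C13 shows one defined π-face; the amine-thiourea relays a proton to the face left open by the indane wall of the carbene (catalyst control, since the ring stereocentres are five bonds away), the azolium enol tautomerises to the acyl azolium, and DMAP-assisted hydrolysis by water forms the acid C15–O bond and frees the carbene, a net internal redox hydration that sets C13 as S; the closest known reaction type is the carbene-catalysed redox esterification of enals with cooperative carbene/hydrogen-bond-donor enantioselective β-protonation of β-aryl β-alkyl enals by alcohols, not yet shown for β,β-dialkyl enals or with water as acyl acceptor.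

**Step 3**
Reactants: 3 labdanolic acid; 4 formic acid
Product: 6 (13S)-8α-formyloxylabdan-15-oic acid, via formic mixed anhydride 5 (not isolated)
Conditions: HCOOH/Ac2O premixed (55 °C, 2 h, then 0 °C; 4 equiv), pyridine, CH2Cl2, 0 → 23 °C; then THF/pH 5 phosphate buffer, 0 °C, 30 min
Reagents that add atoms: formic acid (4), OC=O, delivered as acetic formic anhydride, CC(=O)OC=O
Why: O-formylation by acyl transfer from the small, highly electrophilic acetic formic anhydride reaches the hindered equatorial tertiary 8α-OH without breaking the C8–O bond (retention at C8); the carboxyl group is formylated transiently to 5 and is released by the buffered aqueous work-up, which the tertiary formate survives.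

**Compound list**

1 | (−)-sclareol, (13R)-labd-14-ene-8α,13-diol | C=C[C@](C)(O)CC[C@@H]1[C@@]2(C)CCCC(C)(C)[C@@H]2CC[C@@]1(C)O | starting material
2 | (13E)-8α-hydroxylabd-13-en-15-al | C/C(=C\C=O)CC[C@@H]1[C@@]2(C)CCCC(C)(C)[C@@H]2CC[C@@]1(C)O | intermediate
3 | labdanolic acid, (13S)-8α-hydroxylabdan-15-oic acid | C[C@@H](CC[C@@H]1[C@@]2(C)CCCC(C)(C)[C@@H]2CC[C@@]1(C)O)CC(=O)O | intermediate
4 | formic acid | OC=O | starting material
5 | (13S)-8α-formyloxylabdan-15-oic formic anhydride | C[C@@H](CC[C@@H]1[C@@]2(C)CCCC(C)(C)[C@@H]2CC[C@@]1(C)OC=O)CC(=O)OC=O | intermediate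
6 | (13S)-8α-formyloxylabdan-15-oic acid, (3S)-5-[(1R,2R,4aS,8aS)-2-formyloxy-2,5,5,8a-tetramethyldecahydronaphthalen-1-yl]-3-methylpentanoic acid (CNP0465436.1) | C[C@@H](CC[C@@H]1[C@@]2(C)CCCC(C)(C)[C@@H]2CC[C@@]1(C)OC=O)CC(=O)O | target

**Step count**

Total steps: 3. Longest linear sequence: 3 (from sclareol).

**Steps most likely to fail**

Step 2, the new carbene redox hydration. The risks are low facial selectivity for a β,β-dialkyl enal, loss of 13E geometry under base, and oxa-Michael addition of the 8α-OH to C13; a modest diastereomer ratio would need upgrading by crystallisation of 3. The fallback uses known iminium chemistry and sets out from 2. It can also take the crude 13E/13Z mixture of step 1, because iminium formation is expected to interconvert the two geometric isomers before hydride transfer. Asymmetric counteranion-directed transfer hydrogenation uses the morpholinium salt of (S)-3,3'-bis(2,4,6-triisopropylphenyl)-1,1'-binaphthyl-2,2'-diyl hydrogen phosphate (20 mol %) and diethyl 2,6-dimethyl-1,4-dihydropyridine-3,5-dicarboxylate (1.1 equiv) in dioxane at 50 °C. This gives (13S)-8α-hydroxylabdan-15-al F1. Pinnick oxidation (NaClO2, NaH2PO4, 2-methyl-2-butene, tBuOH/H2O, 0 °C) then comes back to the route at 3.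

Step 1, the oxidative transposition. The acidic chromium reagent may ionise the allylic alcohol and let the 8α-OH close the manoyl oxide ether, and the 13E/13Z ratio may be poor. The 13Z isomer can be re-equilibrated with catalytic morpholinium trifluoroacetate and recycled. The fallback sets out from 1 and keeps both hydroxyls masked during a closed-shell rearrangement. Acetylation (AcCl, N,N-dimethylaniline, CH2Cl2) gives (13R)-labd-14-ene-8α,13-diyl diacetate F2. The [3,3] allylic acetate shift catalysed by divalent palladium, PdCl2(MeCN)2 (5 mol %) in THF at 23 °C, gives (13E)-labd-13-ene-8α,15-diyl diacetate F3. Saponification (KOH, MeOH, reflux) gives (13E)-labd-13-ene-8α,15-diol F4. Chemoselective allylic oxidation (MnO2, CH2Cl2, 23 °C) comes back to the route at 2.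

Step 3, the formylation. The hindered tertiary alcohol may react slowly, the free acid consumes reagent as the mixed anhydride, and some 8-acetate or C8 elimination may appear. The fallback sets out from 3 and protects the acid so that the formylation can be forced. Benzylation (BnBr, K2CO3, DMF, 23 °C) gives benzyl (13S)-8α-hydroxylabdan-15-oate F5. Formylation with excess neat acetic formic anhydride and pyridine at 40 °C gives benzyl (13S)-8α-formyloxylabdan-15-oate F6. Neutral hydrogenolysis (H2, 10% Pd/C, EtOAc, 23 °C) comes back to the route at 6.

**Further compounds**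

F1 | step 2 | (13S)-8α-hydroxylabdan-15-al | C[C@@H](CC[C@@H]1[C@@]2(C)CCCC(C)(C)[C@@H]2CC[C@@]1(C)O)CC=O
F2 | step 1 | (13R)-labd-14-ene-8α,13-diyl diacetate | C=C[C@](C)(OC(C)=O)CC[C@@H]1[C@@]2(C)CCCC(C)(C)[C@@H]2CC[C@@]1(C)OC(C)=O
F3 | step 1 | (13E)-labd-13-ene-8α,15-diyl diacetate | C/C(=C\COC(C)=O)CC[C@@H]1[C@@]2(C)CCCC(C)(C)[C@@H]2CC[C@@]1(C)OC(C)=O
F4 | step 1 | (13E)-labd-13-ene-8α,15-diol | C/C(=C\CO)CC[C@@H]1[C@@]2(C)CCCC(C)(C)[C@@H]2CC[C@@]1(C)O
F5 | step 3 | benzyl (13S)-8α-hydroxylabdan-15-oate | C[C@@H](CC[C@@H]1[C@@]2(C)CCCC(C)(C)[C@@H]2CC[C@@]1(C)O)CC(=O)OCc1ccccc1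
F6 | step 3 | benzyl (13S)-8α-formyloxylabdan-15-oate | C[C@@H](CC[C@@H]1[C@@]2(C)CCCC(C)(C)[C@@H]2CC[C@@]1(C)OC=O)CC(=O)OCc1ccccc1
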